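**Retrosynthetic overview**

1. Locants used below: ring C1–C14 (C3 carries CO2Me, C2=C3 is the enoate, C14 is the stereocentre), side chain C15–C19.
2. Target 20 ⇐ Z-enol triflate 19 ⇐ 14-membered β-keto ester 17 (the C2 oxygen is removed last).
3. 17 ⇐ 16-membered cyclic allyl vinyl ether (C2–O–C16) by [3,3] ring contraction (C1–C14 formed, C16–O broken, 16R → 14R). The ether ⇐ hydroxy allenoate 13 by ring-closing C–O bond formation. Ring order: 16-membered oxacycle first, then the 14-membered carbocycle.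
4. 13 ⇐ propargylic carbonate 12 (Pd/CO); the C16 carbinol ⇐ enal 9 + reverse-prenyl boronate 10 (asymmetric allylboration).
5. 9 ⇐ (2E,6E)-farnesyl bromide 1 + propargyl bromide 2 + formaldehyde, then terminal allylic oxidation.

Assumption: (2E,6E)-farnesyl bromide (1) and 4,4,5,5-tetramethyl-2-(2-methylbut-3-en-2-yl)-1,3,2-dioxaborolane (10) are taken as purchasable catalogue compounds.

**Route**

Step 1
Reactants: 1 (2E,6E)-farnesyl bromide; 2 propargyl bromide
Product: 4 (5E,9E)-6,10,14-trimethylpentadeca-5,9,13-trien-1-yne, via allenylmagnesium bromide 3 (not isolated)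
Conditions: 2, Mg, HgCl2 (cat.), Et2O, 0 °C; then 1, Et2O, 0 °C → rt
Reagents that add atoms: none
Why: SN2 coupling of a primary allylic bromide with allenylmagnesium bromide, which reacts through its γ-carbon (SE2′) to give the 1,5-enyne with the 2E olefin retained; minor allenic and SN2′ isomers are removed by chromatography.

Step 2
Reactants: 4 (5E,9E)-6,10,14-trimethylpentadeca-5,9,13-trien-1-yne
Product: 7 methyl (6E,10E)-7,11,15-trimethylhexadeca-6,10,14-trien-2-yn-1-yl carbonate, via lithium acetylide 5 (not isolated), via lithium propargylic alkoxide 6 (not isolated)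
Conditions: n-BuLi, THF, −78 °C; (CH2O)n, −78 °C → rt; then ClCO2Me, 0 °C
Reagents that add atoms: paraformaldehyde (formaldehyde), C=O; methyl chloroformate, COC(=O)Cl
Why: Acetylide addition to formaldehyde followed by in situ O-acylation of the lithium alkoxide; the substrate has no other acidic or electrophilic site.

Step 3
Reactants: 7 methyl (6E,10E)-7,11,15-trimethylhexadeca-6,10,14-trien-2-yn-1-yl carbonate
Product: 9 methyl (6E,10E,14E)-7,11,15-trimethyl-16-oxohexadeca-6,10,14-trien-2-yn-1-yl carbonate, via C16 allylic alcohol 8 (not isolated)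
Conditions: SeO2 (0.3 equiv), t-BuOOH, salicylic acid (cat.), CH2Cl2, 0 °C → rt (to about 60 % conversion, 7 recycled); filter; MnO2, CH2Cl2, rt
Reagents that add atoms: selenium dioxide (oxygen carrier), O=[Se]=O; tert-butyl hydroperoxide (terminal oxidant), CC(C)(C)OO
Why: Sharpless SeO2/TBHP allylic oxidation (ene/[2,3] sequence) attacks the E-methyl of the terminal trisubstituted olefin, and MnO2 converges the alcohol/aldehyde mixture to the E enal without touching the carbonate or the alkyne.

Step 4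
Reactants: 9 methyl (6E,10E,14E)-7,11,15-trimethyl-16-oxohexadeca-6,10,14-trien-2-yn-1-yl carbonate; 10 4,4,5,5-tetramethyl-2-(2-methylbut-3-en-2-yl)-1,3,2-dioxaborolane
Product: 12 methyl (6E,10E,14E,16R)-16-hydroxy-7,11,15,19-tetramethylicosa-6,10,14,18-tetraen-2-yn-1-yl carbonate, via pinacol borate ester 11 (not isolated)
Conditions: (R)-TRIP (5 mol %), 4 Å MS, toluene, −30 → 0 °C; aq. NaHCO3 work-up
Reagents that add atoms: none
Why: Chiral-phosphoric-acid-catalysed allylboration through a closed chair transition state with allylic transposition of the tertiary boronate, so the linear prenyl carbinol is formed; by analogy with allyl-Bpin additions to aryl and alkenyl aldehydes (R)-TRIP should set 16R, to be checked by Mosher analysis, with (S)-TRIP used if the sense is reversed.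

Step 5
Reactants: 12 methyl (6E,10E,14E,16R)-16-hydroxy-7,11,15,19-tetramethylicosa-6,10,14,18-tetraen-2-yn-1-yl carbonate
Product: 13 methyl (5E,9E,13E,15R)-2-ethenylidene-15-hydroxy-6,10,14,18-tetramethylnonadeca-5,9,13,17-tetraenoate
Conditions: Pd2(dba)3·CHCl3 (2.5 mol %), PPh3 (10 mol %), CO (10 atm), MeOH, 40 °C
Reagents that add atoms: carbon monoxide, [C-]#[O+]
Why: Tsuji carbonylation of a propargylic carbonate: SN2′ oxidative addition and CO2 loss give an allenyl-Pd methoxide, and CO insertion with methoxide transfer gives the 2-substituted buta-2,3-dienoate; the free secondary alcohol and the olefins are inert.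

Step 6
Reactants: 13 methyl (5E,9E,13E,15R)-2-ethenylidene-15-hydroxy-6,10,14,18-tetramethylnonadeca-5,9,13,17-tetraenoate
Product: 17 methyl (4E,8E,12R)-5,9-dimethyl-12-[(2E)-6-methylhepta-2,5-dien-2-yl]-14-oxocyclotetradeca-4,8-diene-1-carboxylate (C1 epimers), via potassium alkoxide 14 (not isolated), via macrocyclic enol ether enolate 15 (not isolated), via ketoester potassium enolate 16 (not isolated)
Conditions: KH (1.5 equiv), 18-crown-6 (1.5 equiv), THF, 25 °C, 13 added by syringe pump over 10 h (final 1 mM), then 40 °C, 2 h; AcOH, 0 °C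
Reagents that add atoms: none
Why: Proposed new method: the C16 potassium alkoxide adds intramolecularly to the central carbon of the allenoate (ring-closing C2–O bond, 16-membered allyl vinyl ether), and the resulting ester-stabilised 2-oxyallyl anion undergoes a carbanion-accelerated Claisen rearrangement at its CH2 terminus (C1–C14 formed, C16–O broken), driven by formation of the β-keto ester enolate. Suprafacial transfer with the prenyl group pseudo-equatorial turns 16R into 14R (ring locant 12R) and gives the E C15=C16 olefin whether the transition state is chair or boat. The closest known reactions are Denmark's carbanion-accelerated Claisen rearrangement of allyl vinyl ethers made from allyl alkoxides and sulfonylallenes, and alkoxide β-additions to allenoates; neither has been shown with an ester-stabilised anion or in a macrocyclising, ring-contracting mode.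

Step 7
Reactants: 17 methyl (4E,8E,12R)-5,9-dimethyl-12-[(2E)-6-methylhepta-2,5-dien-2-yl]-14-oxocyclotetradeca-4,8-diene-1-carboxylate
Product: 19 methyl (1Z,4R,7E,11E)-7,11-dimethyl-4-[(2E)-6-methylhepta-2,5-dien-2-yl]-2-{[(trifluoromethyl)sulfonyl]oxy}cyclotetradeca-1,7,11-triene-1-carboxylate, via lithium Z-enolate 18 (not isolated)
Conditions: Tf2O, sat. aq. LiOH, toluene, 5 °C (biphasic)
Reagents that add atoms: triflic anhydride, O=S(=O)(OS(=O)(=O)C(F)(F)F)C(F)(F)F
Why: The β-keto ester enolises only between the two carbonyls and its lithium enolate is a six-membered chelate, so O-triflation (Frantz-type conditions) gives the Z enol triflate; C14 is not enolisable.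

Step 8
Reactants: 19 methyl (1Z,4R,7E,11E)-7,11-dimethyl-4-[(2E)-6-methylhepta-2,5-dien-2-yl]-2-{[(trifluoromethyl)sulfonyl]oxy}cyclotetradeca-1,7,11-triene-1-carboxylate
Product: 20 methyl (1E,4R,7E,11E)-7,11-dimethyl-4-[(2E)-6-methylhepta-2,5-dien-2-yl]cyclotetradeca-1,7,11-triene-1-carboxylate
Conditions: Pd(OAc)2 (5 mol %), PPh3 (10 mol %), HCO2H, Et3N, DMF, 60 °C
Reagents that add atoms: none
Why: Cacchi-type hydrogenolysis of a vinyl triflate (oxidative addition, formate-derived hydride, reductive elimination) proceeds with retention of olefin geometry, so the Z triflate gives the E enoate; the trisubstituted olefins and C14 are untouched.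

**Compound list**

1 | (2E,6E)-1-bromo-3,7,11-trimethyldodeca-2,6,10-triene (farnesyl bromide) | CC(C)=CCC/C(C)=C/CC/C(C)=C/CBr | starting material
2 | 3-bromoprop-1-yne (propargyl bromide) | C#CCBr | starting material
3 | allenylmagnesium bromide | C=C=C[Mg]Br | intermediate (not isolated)
4 | (5E,9E)-6,10,14-trimethylpentadeca-5,9,13-trien-1-yne | CC(C)=CCC/C(C)=C/CC/C(C)=C/CCC#C | intermediate
5 | lithium acetylide of 4 | CC(C)=CCC/C(C)=C/CC/C(C)=C/CCC#C[Li] | intermediate (not isolated)
6 | lithium (6E,10E)-7,11,15-trimethylhexadeca-6,10,14-trien-2-yn-1-olate | CC(C)=CCC/C(C)=C/CC/C(C)=C/CCC#CCO[Li] | intermediate (not isolated)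
7 | methyl (6E,10E)-7,11,15-trimethylhexadeca-6,10,14-trien-2-yn-1-yl carbonate | CC(C)=CCC/C(C)=C/CC/C(C)=C/CCC#CCOC(=O)OC | intermediate
8 | methyl (6E,10E,14E)-16-hydroxy-7,11,15-trimethylhexadeca-6,10,14-trien-2-yn-1-yl carbonate | OC/C(C)=C/CC/C(C)=C/CC/C(C)=C/CCC#CCOC(=O)OC | intermediate (not isolated)
9 | methyl (6E,10E,14E)-7,11,15-trimethyl-16-oxohexadeca-6,10,14-trien-2-yn-1-yl carbonate | O=C/C(C)=C/CC/C(C)=C/CC/C(C)=C/CCC#CCOC(=O)OC | intermediate
10 | 4,4,5,5-tetramethyl-2-(2-methylbut-3-en-2-yl)-1,3,2-dioxaborolane | C=CC(C)(C)B1OC(C)(C)C(C)(C)O1 | starting material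
11 | pinacol borate ester of 12 (16R) | CC(C)=CC[C@@H](OB1OC(C)(C)C(C)(C)O1)/C(C)=C/CC/C(C)=C/CC/C(C)=C/CCC#CCOC(=O)OC | intermediate (not isolated)
12 | methyl (6E,10E,14E,16R)-16-hydroxy-7,11,15,19-tetramethylicosa-6,10,14,18-tetraen-2-yn-1-yl carbonate | CC(C)=CC[C@@H](O)/C(C)=C/CC/C(C)=C/CC/C(C)=C/CCC#CCOC(=O)OC | intermediate
13 | methyl (5E,9E,13E,15R)-2-ethenylidene-15-hydroxy-6,10,14,18-tetramethylnonadeca-5,9,13,17-tetraenoate | CC(C)=CC[C@@H](O)/C(C)=C/CC/C(C)=C/CC/C(C)=C/CCC(=C=C)C(=O)OC | intermediate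
14 | potassium alkoxide of 13 | CC(C)=CC[C@@H](O[K])/C(C)=C/CC/C(C)=C/CC/C(C)=C/CCC(=C=C)C(=O)OC | intermediate (not isolated)
15 | potassium ester enolate of the 16-membered cyclic allyl vinyl ether (2-methylene-1-oxacyclohexadeca-5,9,13-triene, 16R, 16-prenyl) | C=C1O[C@H](CC=C(C)C)/C(C)=C/CC/C(C)=C/CC/C(C)=C/CCC1=C([O-])OC.[K+] | intermediate (not isolated)
16 | potassium enolate of 17 | COC(=O)C1=C([O-])C[C@H](/C(C)=C/CC=C(C)C)CC/C(C)=C/CC/C(C)=C/CC1.[K+] | intermediate (not isolated)
17 | methyl (4E,8E,12R)-5,9-dimethyl-12-[(2E)-6-methylhepta-2,5-dien-2-yl]-14-oxocyclotetradeca-4,8-diene-1-carboxylate (C1 epimers) | COC(=O)C1C(=O)C[C@H](/C(C)=C/CC=C(C)C)CC/C(C)=C/CC/C(C)=C/CC1 | intermediate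
18 | lithium Z-enolate of 17 | COC(=O)/C1=C(O[Li])/C[C@H](/C(C)=C/CC=C(C)C)CC/C(C)=C/CC/C(C)=C/CC1 | intermediate (not isolated)
19 | methyl (1Z,4R,7E,11E)-7,11-dimethyl-4-[(2E)-6-methylhepta-2,5-dien-2-yl]-2-{[(trifluoromethyl)sulfonyl]oxy}cyclotetradeca-1,7,11-triene-1-carboxylate | COC(=O)/C1=C(OS(=O)(=O)C(F)(F)F)/C[C@H](/C(C)=C/CC=C(C)C)CC/C(C)=C/CC/C(C)=C/CC1 | intermediate
20 | methyl (1E,4R,7E,11E)-7,11-dimethyl-4-[(2E)-6-methylhepta-2,5-dien-2-yl]cyclotetradeca-1,7,11-triene-1-carboxylate | COC(=O)/C1=C/C[C@H](/C(C)=C/CC=C(C)C)CC/C(C)=C/CC/C(C)=C/CC1 | target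

**Step count**

Total steps: 8. Longest linear sequence: 8 (1 → 20).

**Steps most likely to fail**

Step 6 (the proposed new cascade). Possible failures are oligomerisation, alkoxide attack on the methyl ester instead of the allenoate, and rearrangement through the α-carbon. The fallback uses only known chemistry: an acyclic Claisen rearrangement sets C14 and an intramolecular Horner–Wadsworth–Emmons olefination closes the ring. It sets out from enyne 4 and comes back at the target 20. Hydroboration of 4 with dicyclohexylborane and NaBO3 oxidation gives (5E,9E)-6,10,14-trimethylpentadeca-5,9,13-trienal F6. Pinnick oxidation gives the acid F7 and TMSCHN2 the methyl ester F8. LDA and ClP(O)(OEt)2, then a second portion of LDA (phosphate-to-phosphonate 1,3-shift), give the α-phosphono ester F9. SeO2/TBHP then MnO2 as in step 3 give the enal F10, and boronate 10 with (R)-TRIP as in step 4 gives the 15R alcohol F11. Hg(OAc)2-catalysed transvinylation with ethyl vinyl ether gives the allyl vinyl ether F12, which rearranges in toluene at 110 °C to the aldehyde F13 (same suprafacial transfer, R stereocentre, E olefin). LiCl/DBU in MeCN at 1 mM then closes the 14-membered ring to 20; the E enoate is expected to predominate and the Z isomer is separated.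

Step 3 (SeO2 oxidation). The two internal trisubstituted olefins and the propargylic positions can compete with the terminal E-methyl. The fallback functionalises the terminus by the van Tamelen sequence; it sets out from 7 and comes back at 9. NBS in THF/H2O at 0 °C gives the terminal bromohydrin F1, DBU in CH2Cl2 closes it to the 14,15-epoxide F2, and H5IO6 in THF/Et2O cleaves this to the trisnor aldehyde F3. Wittig reaction of F3 with 2-(triphenylphosphoranylidene)propanal in toluene at 90 °C gives the E enal 9.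

Step 4 (catalytic asymmetric prenylboration). The tertiary boronate may react slowly or with low ee on the α-methyl enal. The fallback sets the carbinol by ketone reduction; it sets out from 9 and comes back at 12. Boronate 10 is added without catalyst (toluene, 40 °C) to give the racemic alcohol F4, and Dess–Martin periodinane with NaHCO3 gives the enone F5. (S)-Me-CBS with catecholborane at −78 °C then reduces F5 to 12 (alkenyl as the large group, 16R).

**Further compounds**

F1 | step 3 | methyl (6E,10E)-14-bromo-15-hydroxy-7,11,15-trimethylhexadeca-6,10-dien-2-yn-1-yl carbonate (racemic) | CC(C)(O)C(Br)CC/C(C)=C/CC/C(C)=C/CCC#CCOC(=O)OC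
F2 | step 3 | methyl (6E,10E)-13-(3,3-dimethyloxiran-2-yl)-7,11-dimethyltrideca-6,10-dien-2-yn-1-yl carbonate (racemic) | CC1(C)OC1CC/C(C)=C/CC/C(C)=C/CCC#CCOC(=O)OC
F3 | step 3 | methyl (6E,10E)-7,11-dimethyl-14-oxotetradeca-6,10-dien-2-yn-1-yl carbonate | O=CCC/C(C)=C/CC/C(C)=C/CCC#CCOC(=O)OC
F4 | step 4 | methyl (6E,10E,14E)-16-hydroxy-7,11,15,19-tetramethylicosa-6,10,14,18-tetraen-2-yn-1-yl carbonate (racemic) | CC(C)=CCC(O)/C(C)=C/CC/C(C)=C/CC/C(C)=C/CCC#CCOC(=O)OC
F5 | step 4 | methyl (6E,10E,14E)-7,11,15,19-tetramethyl-16-oxoicosa-6,10,14,18-tetraen-2-yn-1-yl carbonate | CC(C)=CCC(=O)/C(C)=C/CC/C(C)=C/CC/C(C)=C/CCC#CCOC(=O)OC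
F6 | step 6 | (5E,9E)-6,10,14-trimethylpentadeca-5,9,13-trienal | CC(C)=CCC/C(C)=C/CC/C(C)=C/CCCC=O
F7 | step 6 | (5E,9E)-6,10,14-trimethylpentadeca-5,9,13-trienoic acid | CC(C)=CCC/C(C)=C/CC/C(C)=C/CCCC(=O)O
F8 | step 6 | methyl (5E,9E)-6,10,14-trimethylpentadeca-5,9,13-trienoate | CC(C)=CCC/C(C)=C/CC/C(C)=C/CCCC(=O)OC
F9 | step 6 | methyl (5E,9E)-2-(diethoxyphosphoryl)-6,10,14-trimethylpentadeca-5,9,13-trienoate (racemic) | CC(C)=CCC/C(C)=C/CC/C(C)=C/CCC(C(=O)OC)P(=O)(OCC)OCC
F10 | step 6 | methyl (5E,9E,13E)-2-(diethoxyphosphoryl)-6,10,14-trimethyl-15-oxopentadeca-5,9,13-trienoate | O=C/C(C)=C/CC/C(C)=C/CC/C(C)=C/CCC(C(=O)OC)P(=O)(OCC)OCC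
F11 | step 6 | methyl (5E,9E,13E,15R)-2-(diethoxyphosphoryl)-15-hydroxy-6,10,14,18-tetramethylnonadeca-5,9,13,17-tetraenoate | CC(C)=CC[C@@H](O)/C(C)=C/CC/C(C)=C/CC/C(C)=C/CCC(C(=O)OC)P(=O)(OCC)OCC
F12 | step 6 | methyl (5E,9E,13E,15R)-2-(diethoxyphosphoryl)-15-(ethenyloxy)-6,10,14,18-tetramethylnonadeca-5,9,13,17-tetraenoate | CC(C)=CC[C@@H](OC=C)/C(C)=C/CC/C(C)=C/CC/C(C)=C/CCC(C(=O)OC)P(=O)(OCC)OCC
F13 | step 6 | methyl (5E,9E,13R,14E)-2-(diethoxyphosphoryl)-6,10,14,18-tetramethyl-13-(2-oxoethyl)nonadeca-5,9,14,17-tetraenoate | O=CC[C@H](/C(C)=C/CC=C(C)C)CC/C(C)=C/CC/C(C)=C/CCC(C(=O)OC)P(=O)(OCC)OCC
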